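**Plan**

- Locants C1–C9 are those of the bicyclo[3.3.1]nonan-9-one core (C1 carbinol bridgehead, C2–C3 oxirane, C4 OMe, C5 bridgehead, C6 OH, C7 N, C8 CH2, C9 C=O) and are kept for the same carbons in every intermediate.
- Retrosynthetic cuts: the amide N–C(O) bond; C5–C6 (aldol) together with C4–OMe (oxa-Michael), which opens ring B to a cyclohexenone carrying a C8–C7–C6 amino aldehyde chain; C7=C8 (olefination of a C8 aldehyde, C7–H by hydrogenation); the C2–C3 oxirane oxygen; last, the oxygens on C1 and C9.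
- Enabling feature: ring A (C1–C2–C3–C4–C5–C9) with the exocyclic carbon C8 on C1 is a benzoic acid ring in disguise. C8 is the carboxyl carbon, and the tertiary C1–O next to the C9 oxygen is the ipso/ortho cis-diol that a benzoate dioxygenase installs.
- Forward order: ring A is present from the start and is dearomatised in step 1; the oxirane is fused on in step 4; the chain C8–C7–C6 is built in steps 5–9; ring B closes in step 12; the fatty amide is attached last.
- Stereochemistry: C1 (and a temporary C9 carbinol) from the enzyme; C2/C3 by relay from the C1 hydroxyl; C7 from a chiral rhodium catalyst; C4, C5 and C6 in the ring-closing cascade under control of the C1-anchored tether.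

Key step: step 1

Remark: benzoic acid is fed to the cells as its sodium salt (NaOH, pH 7) and recovered as the free acid product after acidification; salt and acid are treated as one compound.
Remark: the γ-hydroxy aldehydes that arise in steps 9 and 12 are assumed to exist almost entirely as spiro-lactols (anomeric mixtures at C6, left undefined in the SMILES) that open reversibly.

**Route**

Step 1
Reactants: 1 benzoic acid
Product: 2 (1S,2R)-1,2-dihydroxycyclohexa-3,5-diene-1-carboxylic acid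
Conditions: Cupriavidus necator B9 whole cells (benzoate-induced, cis-diol dehydrogenase-deficient mutant), fructose, mineral-salts medium, NaOH to pH 7, air, 30 °C; then HCl to pH 3, EtOAc, 0 °C
Reagents that add atoms: dioxygen O=O
Why: The Rieske-type non-haem iron benzoate 1,2-dioxygenase of the cells reduces O2 with two electrons relayed from NADH and transfers both oxygen atoms from an iron-bound (hydro)peroxide to the same face of the ipso and ortho carbons of bound benzoate, so the C1–O and C9–O bonds form together and the arene becomes the cis-diol diene. The closest known reaction type is microbial arene cis-dihydroxylation, here in the ipso,ortho mode that carboxylate-anchored arenes show. No ring is closed; the six-membered carbocycle is kept and becomes ring A. The two new stereocentres, C1 (S) and C9 (R), are fixed solely by the enzyme pocket, because benzoate is flat and achiral. The step needs ipso,ortho rather than ortho,meta regioselectivity, attack on one enantiotopic face, and survival of the diene acid; the carboxylate anchor secures the first two and the blocked diol dehydrogenase of the mutant prevents decarboxylative rearomatisation to catechol. Fructose is respired to regenerate NADH, and cold acidification with prompt extraction limits acid-catalysed dehydration to salicylic acid.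

Step 2
Reactants: 2 (1S,2R)-1,2-dihydroxycyclohexa-3,5-diene-1-carboxylic acid
Product: 3 methyl (1S,2R)-1,2-dihydroxycyclohexa-3,5-diene-1-carboxylate
Conditions: MeI (1.5 equiv), KHCO3 (1.5 equiv), DMF, 23 °C
Reagents that add atoms: iodomethane CI
Why: Carboxylate O-alkylation (SN2 on iodomethane) under bicarbonate is mild enough for the acid-labile diene diol, touches neither hydroxyl nor stereocentre, and keeps C1 electron-poor so that ionisation and aromatisation stay suppressed.

Step 3
Reactants: 3 methyl (1S,2R)-1,2-dihydroxycyclohexa-3,5-diene-1-carboxylate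
Product: 4 methyl (1S,2R)-2-[(tert-butyldimethylsilyl)oxy]-1-hydroxycyclohexa-3,5-diene-1-carboxylate
Conditions: TBSCl (1.2 equiv), imidazole (2.5 equiv), DMF, 0 → 23 °C
Reagents that add atoms: tert-butyldimethylsilyl chloride CC(C)(C)[Si](C)(C)Cl
Why: Chemoselective silyl ether formation, in which the secondary allylic C9 hydroxyl reacts while the hindered tertiary α-hydroxy ester hydroxyl at C1 does not, so the only free hydroxyl left is the one that must direct the epoxidation and the bulky silyl ether covers the C4=C5 side.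

Step 4
Reactants: 4 methyl (1S,2R)-2-[(tert-butyldimethylsilyl)oxy]-1-hydroxycyclohexa-3,5-diene-1-carboxylate
Product: 5 methyl (1S,2S,3R,6S)-3-[(tert-butyldimethylsilyl)oxy]-2-hydroxy-7-oxabicyclo[4.1.0]hept-4-ene-2-carboxylate (oxirane cis to the C1 hydroxyl)
Conditions: VO(acac)2 (5 mol %), t-BuOOH (1.5 equiv, in decane), CH2Cl2, 0 → 23 °C
Reagents that add atoms: tert-butyl hydroperoxide CC(C)(C)OO
Why: Vanadium-catalysed hydroxyl-directed epoxidation, in which the vanadate ester of the C1 tertiary alcohol delivers oxygen intramolecularly to its allylic alkene C2=C3 on the face of the C1–O bond and so sets C2 and C3 cis to that hydroxyl, while C4=C5 is only homoallylic to it and has its α-face covered by the silyl ether.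

Step 5
Reactants: 5 methyl (1S,2S,3R,6S)-3-[(tert-butyldimethylsilyl)oxy]-2-hydroxy-7-oxabicyclo[4.1.0]hept-4-ene-2-carboxylate
Product: 6 (1S,2S,3R,6S)-3-[(tert-butyldimethylsilyl)oxy]-2-(hydroxymethyl)-7-oxabicyclo[4.1.0]hept-4-en-2-ol
Conditions: NaBH4 (3 equiv), MeOH, 0 °C
Reagents that add atoms: none
Why: Borohydride reduction of an α-hydroxy ester, which the neighbouring oxygen activates enough for NaBH4 in methanol, while the vinyl oxirane, silyl ether and alkene are inert and no stereocentre is touched.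

Step 6
Reactants: 6 (1S,2S,3R,6S)-3-[(tert-butyldimethylsilyl)oxy]-2-(hydroxymethyl)-7-oxabicyclo[4.1.0]hept-4-en-2-ol
Product: 7 (1S,2S,3R,6S)-3-[(tert-butyldimethylsilyl)oxy]-2-hydroxy-7-oxabicyclo[4.1.0]hept-4-ene-2-carbaldehyde
Conditions: IBX (1.5 equiv), DMSO, 23 °C
Reagents that add atoms: none
Why: IBX oxidation of the primary alcohol to the C8 aldehyde, chosen because it does not cleave 1,2-diols, cannot oxidise the tertiary C1 hydroxyl, and gives an aldehyde whose quaternary α-carbon cannot enolise.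

Step 7
Reactants: 7 (1S,2S,3R,6S)-3-[(tert-butyldimethylsilyl)oxy]-2-hydroxy-7-oxabicyclo[4.1.0]hept-4-ene-2-carbaldehyde; 8 trimethyl N-(benzyloxycarbonyl)-2-phosphonoglycinate (racemic)
Product: 9 methyl (Z)-2-{[(benzyloxy)carbonyl]amino}-3-[(1S,2S,3R,6S)-3-[(tert-butyldimethylsilyl)oxy]-2-hydroxy-7-oxabicyclo[4.1.0]hept-4-en-2-yl]prop-2-enoate
Conditions: 8 (1.3 equiv), N,N,N′,N′-tetramethylguanidine (1.25 equiv), THF, −78 → 0 °C
Reagents that add atoms: none
Why: Horner–Wadsworth–Emmons olefination of the aldehyde with the phosphonoglycinate anion, which forms the C8=C7 bond and should give mainly the (Z)-dehydroamino ester that this reagent class prefers, either geometry being usable in the next step.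

Step 8
Reactants: 9 methyl (Z)-2-{[(benzyloxy)carbonyl]amino}-3-[(1S,2S,3R,6S)-3-[(tert-butyldimethylsilyl)oxy]-2-hydroxy-7-oxabicyclo[4.1.0]hept-4-en-2-yl]prop-2-enoate
Product: 10 methyl (2S)-2-{[(benzyloxy)carbonyl]amino}-3-[(1S,2S,3R,6S)-3-[(tert-butyldimethylsilyl)oxy]-2-hydroxy-7-oxabicyclo[4.1.0]hept-4-en-2-yl]propanoate
Conditions: [Rh(cod)((S,S)-Et-DuPhos)]OTf (2 mol %), H2 (6 bar), degassed THF, 23 °C
Reagents that add atoms: none
Why: Rhodium–bisphospholane asymmetric hydrogenation of an α-(acylamino)acrylate, in which the enamide chelates the cationic rhodium centre through its carbamate oxygen and the (S,S)-ligand delivers H2 to the face that gives (S)-C7, while the ring alkene cannot chelate and should stay.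

Step 9
Reactants: 10 methyl (2S)-2-{[(benzyloxy)carbonyl]amino}-3-[(1S,2S,3R,6S)-3-[(tert-butyldimethylsilyl)oxy]-2-hydroxy-7-oxabicyclo[4.1.0]hept-4-en-2-yl]propanoate
Product: 12 benzyl N-[(3S,5S,6R,9S,10S)-6-[(tert-butyldimethylsilyl)oxy]-9,10-epoxy-2-hydroxy-1-oxaspiro[4.5]dec-7-en-3-yl]carbamate (spiro-lactol; both anomers), via open hydroxy aldehyde 11 (not isolated)
Conditions: i-Bu2AlH (3.3 equiv), CH2Cl2, −78 °C; MeOH, then aq. potassium sodium tartrate
Reagents that add atoms: none
Why: Low-temperature partial reduction of the ester with i-Bu2AlH, whose aluminium hemiacetal persists at −78 °C and releases aldehyde 11 only on work-up, after which the γ-hydroxy aldehyde closes onto the C1 hydroxyl to the five-membered lactol, a form that shields the C7 stereocentre from enolisation.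

Step 10
Reactants: 12 benzyl N-[(3S,5S,6R,9S,10S)-6-[(tert-butyldimethylsilyl)oxy]-9,10-epoxy-2-hydroxy-1-oxaspiro[4.5]dec-7-en-3-yl]carbamate
Product: 13 benzyl N-[(3S,5R,6R,9S,10S)-9,10-epoxy-2,6-dihydroxy-1-oxaspiro[4.5]dec-7-en-3-yl]carbamate
Conditions: n-Bu4NF (1.5 equiv), AcOH (1.5 equiv), THF, 0 → 23 °C
Reagents that add atoms: none
Why: Fluoride-mediated desilylation, buffered with acetic acid so that neither the oxirane nor the lactol meets a free alkoxide, with no change at any stereocentre.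

Step 11
Reactants: 13 benzyl N-[(3S,5R,6R,9S,10S)-9,10-epoxy-2,6-dihydroxy-1-oxaspiro[4.5]dec-7-en-3-yl]carbamate
Product: 14 benzyl N-[(3S,5S,9S,10S)-9,10-epoxy-2-hydroxy-6-oxo-1-oxaspiro[4.5]dec-7-en-3-yl]carbamate
Conditions: IBX (1.5 equiv), DMSO, 23 °C
Reagents that add atoms: none
Why: IBX oxidation of the secondary allylic alcohol to the C9 enone, a reagent that oxidises γ-lactols only sluggishly, so the auxiliary C9 stereocentre of the dihydroxylation becomes the sp2 carbon of the target without loss of the masked aldehyde.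

Step 12
Reactants: 14 benzyl N-[(3S,5S,9S,10S)-9,10-epoxy-2-hydroxy-6-oxo-1-oxaspiro[4.5]dec-7-en-3-yl]carbamate
Product: 17 benzyl N-[(1S,2S,3S,4S,5S,6R,7S)-2,3-epoxy-1,6-dihydroxy-4-methoxy-9-oxobicyclo[3.3.1]nonan-7-yl]carbamate, via open keto aldehyde 15 (not isolated), via methoxy ketone 16 (not isolated)
Conditions: NaOMe (0.2 equiv), MeOH, −20 → 0 °C; AcOH quench
Reagents that add atoms: methanol CO
Why: Base-mediated oxa-Michael/intramolecular aldol cascade in which methoxide adds reversibly to C4 of the enone in the ring-opened lactol 15 and the enolate of 16 is trapped at C5 by the tethered aldehyde in a chair-like 6-(enolendo)-exo-trig closure that forms ring B; the tether reaches C5 only across the β-face with C8 pseudo-axial, a geometry that leaves room for hydrogen but not for methoxy in the transannular position at C4, so the closure drains the adduct with the methoxy group α (anti addition across C4=C5, C5 set by the tether), a sodium ion bridging enolate and aldehyde oxygens turns the new C6 hydroxyl exo and cis to the equatorial carbamate, and β-elimination of methanol from the product is blocked because C5 is now a bridgehead (Bredt's rule).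

Step 13
Reactants: 17 benzyl N-[(1S,2S,3S,4S,5S,6R,7S)-2,3-epoxy-1,6-dihydroxy-4-methoxy-9-oxobicyclo[3.3.1]nonan-7-yl]carbamate
Product: 18 (1S,2S,3S,4S,5S,6R,7S)-7-amino-2,3-epoxy-1,6-dihydroxy-4-methoxybicyclo[3.3.1]nonan-9-one
Conditions: H2 (1 bar), Pd/C (10 wt % Pd), EtOAc–MeOH, 23 °C
Reagents that add atoms: none
Why: Palladium-catalysed hydrogenolysis of the benzyl carbamate, applied only now that no alkene is left, with an oxirane that is neither allylic nor benzylic and a hindered bridging ketone that should both survive neutral hydrogenation at ambient pressure.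

Step 14
Reactants: 18 (1S,2S,3S,4S,5S,6R,7S)-7-amino-2,3-epoxy-1,6-dihydroxy-4-methoxybicyclo[3.3.1]nonan-9-one; 19 (E)-dodec-2-enoic acid
Product: 21 (2E)-N-[(1S,2S,3S,4S,5S,6R,7S)-2,3-epoxy-1,6-dihydroxy-4-methoxy-9-oxobicyclo[3.3.1]nonan-7-yl]dodec-2-enamide, via benzotriazolyl ester 20 (not isolated)
Conditions: 19 (1.1 equiv), EDC·HCl (1.3 equiv), HOBt (1.3 equiv), CH2Cl2–DMF, 0 → 23 °C
Reagents that add atoms: none
Why: Carbodiimide/HOBt amide coupling through active ester 20, which acylates the primary amine far faster than the secondary and tertiary hydroxyls and is too mild to isomerise the (E)-enoyl unit or open the oxirane.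

**Compound list**

1 | benzoic acid | OC(=O)c1ccccc1 | starting material
2 | (1S,2R)-1,2-dihydroxycyclohexa-3,5-diene-1-carboxylic acid | OC(=O)[C@@]1(O)[C@H](O)C=CC=C1 | intermediate
3 | methyl (1S,2R)-1,2-dihydroxycyclohexa-3,5-diene-1-carboxylate | COC(=O)[C@@]1(O)[C@H](O)C=CC=C1 | intermediate
4 | methyl (1S,2R)-2-[(tert-butyldimethylsilyl)oxy]-1-hydroxycyclohexa-3,5-diene-1-carboxylate | COC(=O)[C@@]1(O)[C@H](O[Si](C)(C)C(C)(C)C)C=CC=C1 | intermediate
5 | methyl (1S,2S,3R,6S)-3-[(tert-butyldimethylsilyl)oxy]-2-hydroxy-7-oxabicyclo[4.1.0]hept-4-ene-2-carboxylate | COC(=O)[C@@]2(O)[C@H](O[Si](C)(C)C(C)(C)C)C=C[C@@H]1O[C@@H]12 | intermediate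
6 | (1S,2S,3R,6S)-3-[(tert-butyldimethylsilyl)oxy]-2-(hydroxymethyl)-7-oxabicyclo[4.1.0]hept-4-en-2-ol | OC[C@@]2(O)[C@H](O[Si](C)(C)C(C)(C)C)C=C[C@@H]1O[C@@H]12 | intermediate
7 | (1S,2S,3R,6S)-3-[(tert-butyldimethylsilyl)oxy]-2-hydroxy-7-oxabicyclo[4.1.0]hept-4-ene-2-carbaldehyde | O=C[C@@]2(O)[C@H](O[Si](C)(C)C(C)(C)C)C=C[C@@H]1O[C@@H]12 | intermediate
8 | trimethyl N-(benzyloxycarbonyl)-2-phosphonoglycinate (racemic) | COC(=O)C(NC(=O)OCc1ccccc1)P(=O)(OC)OC | starting material
9 | methyl (Z)-2-{[(benzyloxy)carbonyl]amino}-3-[(1S,2S,3R,6S)-3-[(tert-butyldimethylsilyl)oxy]-2-hydroxy-7-oxabicyclo[4.1.0]hept-4-en-2-yl]prop-2-enoate | COC(=O)/C(NC(=O)OCc1ccccc1)=C/[C@@]2(O)[C@H](O[Si](C)(C)C(C)(C)C)C=C[C@@H]1O[C@@H]12 | intermediate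
10 | methyl (2S)-2-{[(benzyloxy)carbonyl]amino}-3-[(1S,2S,3R,6S)-3-[(tert-butyldimethylsilyl)oxy]-2-hydroxy-7-oxabicyclo[4.1.0]hept-4-en-2-yl]propanoate | COC(=O)[C@@H](NC(=O)OCc1ccccc1)C[C@@]2(O)[C@H](O[Si](C)(C)C(C)(C)C)C=C[C@@H]1O[C@@H]12 | intermediate
11 | benzyl N-[(2S)-1-[(1S,2S,3R,6S)-3-[(tert-butyldimethylsilyl)oxy]-2-hydroxy-7-oxabicyclo[4.1.0]hept-4-en-2-yl]-3-oxopropan-2-yl]carbamate (open hydroxy aldehyde; not isolated) | O=C[C@@H](NC(=O)OCc1ccccc1)C[C@@]2(O)[C@H](O[Si](C)(C)C(C)(C)C)C=C[C@@H]1O[C@@H]12 | intermediate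
12 | benzyl N-[(3S,5S,6R,9S,10S)-6-[(tert-butyldimethylsilyl)oxy]-9,10-epoxy-2-hydroxy-1-oxaspiro[4.5]dec-7-en-3-yl]carbamate (spiro-lactol; both anomers) | OC1O[C@]2(C[C@@H]1NC(=O)OCc1ccccc1)[C@H](O[Si](C)(C)C(C)(C)C)C=C[C@@H]3O[C@@H]32 | intermediate
13 | benzyl N-[(3S,5R,6R,9S,10S)-9,10-epoxy-2,6-dihydroxy-1-oxaspiro[4.5]dec-7-en-3-yl]carbamate | OC1O[C@]2(C[C@@H]1NC(=O)OCc1ccccc1)[C@H](O)C=C[C@@H]3O[C@@H]32 | intermediate
14 | benzyl N-[(3S,5S,9S,10S)-9,10-epoxy-2-hydroxy-6-oxo-1-oxaspiro[4.5]dec-7-en-3-yl]carbamate | OC1O[C@]2(C[C@@H]1NC(=O)OCc1ccccc1)C(=O)C=C[C@@H]3O[C@@H]32 | intermediate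
15 | benzyl N-[(2S)-1-[(1S,2S,6S)-2-hydroxy-3-oxo-7-oxabicyclo[4.1.0]hept-4-en-2-yl]-3-oxopropan-2-yl]carbamate (open keto aldehyde; not isolated) | O=C[C@@H](NC(=O)OCc1ccccc1)C[C@@]2(O)C(=O)C=C[C@@H]1O[C@@H]12 | intermediate
16 | benzyl N-[(2S)-1-[(1S,2S,5S,6S)-2-hydroxy-5-methoxy-3-oxo-7-oxabicyclo[4.1.0]heptan-2-yl]-3-oxopropan-2-yl]carbamate (methoxy ketone, reacting as its enolate; not isolated) | O=C[C@@H](NC(=O)OCc1ccccc1)C[C@@]2(O)C(=O)C[C@H](OC)[C@@H]1O[C@@H]12 | intermediate
17 | benzyl N-[(1S,2S,3S,4S,5S,6R,7S)-2,3-epoxy-1,6-dihydroxy-4-methoxy-9-oxobicyclo[3.3.1]nonan-7-yl]carbamate | O=C(OCc1ccccc1)N[C@H]1C[C@@]2(O)C(=O)[C@@H]([C@H]1O)[C@H](OC)[C@@H]1O[C@@H]12 | intermediate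
18 | (1S,2S,3S,4S,5S,6R,7S)-7-amino-2,3-epoxy-1,6-dihydroxy-4-methoxybicyclo[3.3.1]nonan-9-one | N[C@H]1C[C@@]2(O)C(=O)[C@@H]([C@H]1O)[C@H](OC)[C@@H]1O[C@@H]12 | intermediate
19 | (E)-dodec-2-enoic acid | CCCCCCCCC/C=C/C(=O)O | starting material
20 | 1H-benzotriazol-1-yl (E)-dodec-2-enoate (not isolated) | CCCCCCCCC/C=C/C(=O)On1nnc2ccccc12 | intermediate
21 | (2E)-N-[(1S,2S,3S,4S,5S,6R,7S)-2,3-epoxy-1,6-dihydroxy-4-methoxy-9-oxobicyclo[3.3.1]nonan-7-yl]dodec-2-enamide | CCCCCCCCC/C=C/C(=O)N[C@H]1C[C@@]2(O)C(=O)[C@@H]([C@H]1O)[C@H](OC)[C@@H]1O[C@@H]12 | target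

**Step count and risks**

Total step count: 14. Longest linear sequence: 14 steps (1 → 21); 8 and 19 are used as purchased.

Steps most likely to fail:

1. Step 12. The aldol may close through an open transition state with the aldehyde oxygen anti to the enolate oxygen, or equilibrate by retro-aldol, so that the C6 carbinol ends up endo and trans to nitrogen. The fallback sets C6 by neighbouring-group inversion instead of in the aldol. It sets out from 14, whose cascade would then give benzyl N-[(1S,2S,3S,4S,5S,6S,7S)-2,3-epoxy-1,6-dihydroxy-4-methoxy-9-oxobicyclo[3.3.1]nonan-7-yl]carbamate F1. Hydrogenolysis as in step 13 would give the C6-epimeric amine F2, and coupling with 19 as in step 14 the C6-epimeric amide F3. Et2NSF3 in CH2Cl2 at −78 °C should activate the C6 hydroxyl and let the amide oxygen displace it from the exo face with inversion, giving the cis-fused 2-[(E)-undec-1-enyl]oxazoline F4. Dilute aqueous acid at 0 °C would open F4 to the O6-acyl amine F5 (as its ammonium salt), and at pH 8 the acyl group migrates from oxygen to nitrogen. The fallback comes back to the route at 21.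

2. Step 4. Oxygen transfer to C2=C3 may be slow because this alkene sits next to the ester-bearing C1 and is the less electron-rich of the two, so undirected attack on C4=C5 or Lewis-acid opening of the vinyl oxirane could compete. The fallback removes the ester before the epoxidation. It sets out from 4: NaBH4 in MeOH at 0 °C would give (1R,6R)-6-[(tert-butyldimethylsilyl)oxy]-1-(hydroxymethyl)cyclohexa-2,4-dien-1-ol F6, kept free of acid because this dienol aromatises easily. Ac2O/pyridine at 0 °C would acetylate only the primary hydroxyl to [(1R,6R)-6-[(tert-butyldimethylsilyl)oxy]-1-hydroxycyclohexa-2,4-dien-1-yl]methyl acetate F7. The C1 carbinol is then an ordinary tertiary allylic alcohol, and VO(acac)2/t-BuOOH should deliver [(1S,2S,3R,6S)-3-[(tert-butyldimethylsilyl)oxy]-2-hydroxy-7-oxabicyclo[4.1.0]hept-4-en-2-yl]methyl acetate F8. K2CO3 in MeOH removes the acetate, and the fallback comes back to the route at 6.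

3. Step 8. The enamide carries a fully substituted, hydroxylated carbon at its β-position, so hydrogen uptake may be sluggish, and the C1 hydroxyl may bind rhodium and compete with the ligand for facial control at C7. The fallback replaces catalyst control by separation and recycling of C7 epimers. It sets out from 9: the achiral, less hindered [Rh(nbd)(dppb)]BF4 under H2 in CH2Cl2 would give methyl 2-{[(benzyloxy)carbonyl]amino}-3-[(1S,2S,3R,6S)-3-[(tert-butyldimethylsilyl)oxy]-2-hydroxy-7-oxabicyclo[4.1.0]hept-4-en-2-yl]propanoate as both C7 epimers F9. Catalytic DBU in toluene at 40 °C should lactonise the γ-hydroxy ester onto the C1 hydroxyl, giving the rigid spiro-lactones benzyl N-[(3S,5S,6R,9S,10S)-6-[(tert-butyldimethylsilyl)oxy]-9,10-epoxy-2-oxo-1-oxaspiro[4.5]dec-7-en-3-yl]carbamate F10 and its (3R)-epimer F11, which should separate on silica. F11 is re-equilibrated at the carbon α to the lactone carbonyl with DBU and recycled. F10 is also what 10 would give if it cyclised on standing. i-Bu2AlH at −78 °C reduces F10 to the lactol, and the fallback comes back to the route at 12.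

**Further compounds**

F1 | step 12 | benzyl N-[(1S,2S,3S,4S,5S,6S,7S)-2,3-epoxy-1,6-dihydroxy-4-methoxy-9-oxobicyclo[3.3.1]nonan-7-yl]carbamate (C6 epimer of 17) | O=C(OCc1ccccc1)N[C@H]1C[C@@]2(O)C(=O)[C@@H]([C@@H]1O)[C@H](OC)[C@@H]1O[C@@H]12
F2 | step 12 | (1S,2S,3S,4S,5S,6S,7S)-7-amino-2,3-epoxy-1,6-dihydroxy-4-methoxybicyclo[3.3.1]nonan-9-one (C6 epimer of 18) | N[C@H]1C[C@@]2(O)C(=O)[C@@H]([C@@H]1O)[C@H](OC)[C@@H]1O[C@@H]12
F3 | step 12 | (2E)-N-[(1S,2S,3S,4S,5S,6S,7S)-2,3-epoxy-1,6-dihydroxy-4-methoxy-9-oxobicyclo[3.3.1]nonan-7-yl]dodec-2-enamide (C6 epimer of 21) | CCCCCCCCC/C=C/C(=O)N[C@H]1C[C@@]2(O)C(=O)[C@@H]([C@@H]1O)[C@H](OC)[C@@H]1O[C@@H]12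
F4 | step 12 | cis-fused 2-[(E)-undec-1-enyl]-4,5-dihydrooxazole spanning O6 and N7 of the core (C6 inverted to the configuration of 21) | CCCCCCCCC/C=C/C1=N[C@H]2C[C@@]3(O)C(=O)[C@@H]([C@H]2O1)[C@H](OC)[C@@H]2O[C@@H]23
F5 | step 12 | (1S,2S,3S,4S,5S,6R,7S)-7-amino-2,3-epoxy-1-hydroxy-4-methoxy-9-oxobicyclo[3.3.1]nonan-6-yl (E)-dodec-2-enoate | N[C@H]1C[C@@]2(O)C(=O)[C@@H]([C@H]1OC(=O)/C=C/CCCCCCCCC)[C@H](OC)[C@@H]1O[C@@H]12
F6 | step 4 | (1R,6R)-6-[(tert-butyldimethylsilyl)oxy]-1-(hydroxymethyl)cyclohexa-2,4-dien-1-ol | OC[C@@]1(O)[C@H](O[Si](C)(C)C(C)(C)C)C=CC=C1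
F7 | step 4 | [(1R,6R)-6-[(tert-butyldimethylsilyl)oxy]-1-hydroxycyclohexa-2,4-dien-1-yl]methyl acetate | CC(=O)OC[C@@]1(O)[C@H](O[Si](C)(C)C(C)(C)C)C=CC=C1
F8 | step 4 | [(1S,2S,3R,6S)-3-[(tert-butyldimethylsilyl)oxy]-2-hydroxy-7-oxabicyclo[4.1.0]hept-4-en-2-yl]methyl acetate | CC(=O)OC[C@@]2(O)[C@H](O[Si](C)(C)C(C)(C)C)C=C[C@@H]1O[C@@H]12
F9 | step 8 | methyl 2-{[(benzyloxy)carbonyl]amino}-3-[(1S,2S,3R,6S)-3-[(tert-butyldimethylsilyl)oxy]-2-hydroxy-7-oxabicyclo[4.1.0]hept-4-en-2-yl]propanoate (both C7 epimers) | COC(=O)C(NC(=O)OCc1ccccc1)C[C@@]2(O)[C@H](O[Si](C)(C)C(C)(C)C)C=C[C@@H]1O[C@@H]12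
F10 | step 8 | benzyl N-[(3S,5S,6R,9S,10S)-6-[(tert-butyldimethylsilyl)oxy]-9,10-epoxy-2-oxo-1-oxaspiro[4.5]dec-7-en-3-yl]carbamate | O=C1O[C@]2(C[C@@H]1NC(=O)OCc1ccccc1)[C@H](O[Si](C)(C)C(C)(C)C)C=C[C@@H]3O[C@@H]32
F11 | step 8 | benzyl N-[(3R,5S,6R,9S,10S)-6-[(tert-butyldimethylsilyl)oxy]-9,10-epoxy-2-oxo-1-oxaspiro[4.5]dec-7-en-3-yl]carbamate | O=C1O[C@]2(C[C@H]1NC(=O)OCc1ccccc1)[C@H](O[Si](C)(C)C(C)(C)C)C=C[C@@H]3O[C@@H]32
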